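Assumption: the target is taken as the constitution written in its SMILES string, an achiral hexamer with no stereocentre and freely rotating aryl ether bonds. The only stereocentre of the route (the carbinol carbon of 30) is racemic and disappears in the key step.

## The problem

The target is a linear chain of six benzene rings joined only by diaryl ether oxygens (A–O–B–O–C–O–D–O–E–O–F, lettered in SMILES order) and carrying sixteen free phenolic hydroxyls. There is no stereocentre, so the task is to form five aryl–O–aryl bonds at the right positions and to tell the five ether oxygens from the sixteen hydroxyl oxygens. Each ether oxygen sits, on one of its two rings, on a carbon flanked by two oxygenated carbons (ring A C2, ring B C4, ring C C6, ring D C4, ring E C6). Every coupling therefore involves a 2,6-disubstituted phenol, and the B–O–C and D–O–E ethers are crowded on both sides. Rings C and E each carry five contiguous oxygens and one hydrogen, with two adjacent aryl ethers (C1 and C6), a pattern that is hard to reach by substitution of an existing arene. The free polyphenol, with its pyrogallol and hydroxyquinol units, oxidises readily in air and base, so it must be released last under neutral conditions; the ynol ether, cyclobutenone, quinone and hydroquinone intermediates also need acid-free or oxygen-free handling. Ring E (C1 bearing the ring D oxygen, C2 the hydrogen, C3 to C5 hydroxyls, C6 the ring F oxygen) is the opening: C3 to C6 are four contiguous oxygenated carbons, as in squaric acid, and C1–C2 is an oxygen-bearing two-carbon unit, as in an aryloxyacetylene. Only the C6–C1 bond has to be closed.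

## Retrosynthesis

**Protecting groups.** Target 40 is traced back to its hexadecabenzyl ether 39. Benzyl is chosen for all sixteen hydroxyls because one neutral hydrogenolysis then releases the air-sensitive polyphenol with toluene as the only by-product. Methyl ethers would need a Lewis acid on a sixteen-fold scale.

**Ring E to ring F ether.** The C6–O bond of ring E to ring F is cut in 39, giving phenol 35 and 5-bromo-1,2,3-tris(benzyloxy)benzene 38. The crowded partner is the nucleophile and the halide has no ortho substituent, the only workable polarity for a copper-mediated coupling. Bromide 38 comes from 5-bromo-1,2,3-trimethoxybenzene 36 through triol 37.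

**Differentiating the ring E hydroxyls.** Phenol 35 is the monobenzyl ether of hydroquinone 34, which is the reduction product of quinone 33. The two hydroxyls of 34 differ sharply in their surroundings: one has a C–H neighbour, the other lies between a benzyloxy group and the ring D aryloxy group. Benzylation is asked to pick the first.

**Key disconnection.** The C6–C1 bond of ring E is cut in quinone 33, leading back through enynyl ketene 31 to racemic cyclobutenone 30. This is preferred over stepwise oxygenation of an arene because all five oxygens and the single hydrogen of ring E arrive at once, already differentiated by origin: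
- two benzyloxy groups come from the squarate;
- the two quinone oxygens come from the squarate carbonyl groups;
- the ring D ether comes from the ynol ether.

The most crowded ether of the molecule (D–O–E, 2,6-disubstituted on ring D and ortho-substituted on ring E) is thus never made by aryl–O coupling. The forward reaction must close the six-membered rather than the five-membered ring.

**Cyclobutenone.** The bond between the carbinol carbon and the alkyne is cut in 30, giving dibenzyl squarate 27 (from squaric acid 26) and the lithium acetylide derived from (E)-1,2-dichlorovinyl ether 25. Ether 25 comes from tetrameric phenol 22 and trichloroethylene 23. The symmetric squarate removes any choice of carbonyl group.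

**Tetramer.** Phenol 22 is cut at the C–O–D ether into trimeric phenol 20 and bromide 10, with the ring D hydroxyl masked as a methoxymethyl ether in 21. Phenol 20 is cut at the B–O–C ether into dimeric phenol 12 and ring C iodide 18. Phenol 12 is cut at the A–O–B ether into ring A phenol 4 and, again, bromide 10. In each case the nucleophile is the 2,6-disubstituted phenol. One building block, 10, serves rings B and D. The only halide with an ortho substituent is 18, which is therefore an iodide.

**Building blocks.**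
- Phenol 4 comes from 2,4,6-trihydroxybenzaldehyde 1 by benzylation (2) and Baeyer–Villiger oxidation.
- Bromide 10 comes from 1,3-bis(benzyloxy)benzene 5 by ortho-lithiation, borylation and oxidation (8), para-bromination (9) and acetal protection.
- Iodide 18 comes from 2,3,4-trihydroxybenzaldehyde 13 by benzylation (14), Baeyer–Villiger oxidation (16), ortho-iodination (17) and acetal protection.

Aldehydes serve as masked phenols because the oxidation puts the hydroxyl exactly where the next ether is needed.

## Roads not taken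

Alternative 1: Both ether bonds of ring B are cut, and ring B enters as a double electrophile, the cyclopentadienyl complex of divalent ruthenium A1 with 2,5-dichloro-1,3-bis(methoxymethoxy)benzene. In one pot the phenoxide of ring A (compound 4 would serve) would displace the unhindered chloride and the phenoxide of the CDEF tetramer A2 the chloride between the two acetals; irradiation in acetonitrile would release hexamer A3.
- Merits: substitution on the cationic arene complex runs near room temperature and tolerates ortho substituents on both partners better than copper catalysis. It is better than the chosen plan at the B–O–C ether (step 12) and more convergent (1 + 1 + 4).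
- Weak points: ruthenium is stoichiometric; the order of the two substitutions rests on a rate difference between the chlorides; the acetals on ring B add a second deprotection. Above all, A2 already contains ring E with all five oxygens and both of its ethers, so the hardest ring is postponed, not solved.
- Comparison: the chosen plan sets against the milder ether formation a ring E whose oxygens are differentiated by construction and the use of catalytic copper only. Its price is a longer linear sequence with four crowded copper couplings.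

Alternative 2: Two C–C bonds of ring B are cut. The 2-aryloxy-3-(dimethylamino)acrolein A4 (from phenol 4 by way of the aryloxyacetic acid) and 1,3-bis(benzyloxy)acetone A5 would condense under NaOEt to AB phenol A6, which is identical with compound 12.
- Merits: the A–O–B ether is made by simple alkylation of a phenol, without copper and without a protecting-group change on ring B. For this one bond it is at least as good as steps 6 and 7.
- Weak points: the enolate of an alpha-benzyloxy ketone can eliminate benzyloxide or self-condense, and the aryloxy-substituted vinylogous formamide is a weak electrophile. The reaction delivers only the dimer, the least demanding part of the molecule, and leaves rings C and E untouched.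
- Comparison: about four steps from 4 to 12, against two from 4 plus three for bromide 10. Because 10 is used a second time for ring D, the chosen plan loses nothing here, and its de novo ring construction is spent on ring E, where no substitution chemistry is available.

Alternative 3: Two C–C bonds of ring A are cut. Dimethyl 1,3-acetonedicarboxylate A7 and the aryloxymalonate A8 of the BCDEF pentamer would undergo Claisen–Dieckmann condensation under NaOMe to give A9, with ring A as a dimethyl 2,4,6-trihydroxy-5-aryloxyisophthalate. Saponification, double decarboxylation and hydrogenolysis would follow.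
- Merits: the hindered oxygen of ring A is introduced by alkylation with a halomalonate, and ring A needs no protecting groups.
- Weak points: the ring built de novo is the simplest one, available as 1. The condensation and the decarboxylation of an oxidation-prone free phloroglucinol come at the very end, on a pentamer with thirteen benzyl ethers. A8 presupposes four of the five ether bonds and the whole of ring E.
- Comparison: the A–O–B ether is the easiest coupling of the chosen route (step 6, unhindered bromide), so Alternative 3 replaces the least problematic step with a long endgame. Its one advantage, fewer benzyl groups on ring A, does not outweigh this.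

Key step: step 19

## Route

In the names below, "ABCD-aryl" stands for 2,6-bis(benzyloxy)-4-{2,3,4-tris(benzyloxy)-6-[2,6-bis(benzyloxy)-4-(2,4,6-tris(benzyloxy)phenoxy)phenoxy]phenoxy}phenyl, and Bn is benzyl.

Step 1
Reactants: 1 2,4,6-trihydroxybenzaldehyde
Product: 2 2,4,6-tris(benzyloxy)benzaldehyde
Conditions: BnBr, K2CO3, DMF, 60 °C
Reagents that add atoms: benzyl bromide, BrCc1ccccc1
Why: Williamson ether synthesis; the formyl group deactivates the ring carbons, so O- rather than C-benzylation of the phloroglucinol nucleus is expected, and warming overcomes the hydrogen bonds of the two ortho hydroxyls.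

Step 2
Reactants: 2 2,4,6-tris(benzyloxy)benzaldehyde
Product: 4 2,4,6-tris(benzyloxy)phenol, via 2,4,6-tris(benzyloxy)phenyl formate 3 (not isolated)
Conditions: mCPBA, CH2Cl2, 0 °C to rt; aq Na2SO3; then K2CO3, MeOH, rt
Reagents that add atoms: mCPBA, OOC(=O)c1cccc(Cl)c1
Why: Baeyer–Villiger (Dakin-type) oxidation in which the electron-rich aryl group migrates; the formate shields the new phenol from peracid until the quench and is then methanolysed.

Step 3
Reactants: 5 1,3-bis(benzyloxy)benzene
Product: 8 2,6-bis(benzyloxy)phenol, via 2,6-bis(benzyloxy)phenyllithium 6 (not isolated), via dimethyl 2,6-bis(benzyloxy)phenylboronate 7 (not isolated)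
Conditions: n-BuLi, THF, 0 °C to rt; B(OMe)3, −78 °C to rt; 30% H2O2, aq NaOH, 0 °C
Reagents that add atoms: hydrogen peroxide, OO
Why: Directed ortho-metalation at the carbon flanked by both benzyloxy groups, borylation and oxidative conversion of C–B into C–O, the standard way from 1,3-dialkoxybenzenes to 2,6-dialkoxyphenols.

Step 4
Reactants: 8 2,6-bis(benzyloxy)phenol
Product: 9 4-bromo-2,6-bis(benzyloxy)phenol
Conditions: NBS, NaH (cat.), CHCl3, −45 °C to rt
Reagents that add atoms: N-bromosuccinimide, O=C1CCC(=O)N1Br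
Why: Electrophilic aromatic bromination; with both ortho positions blocked the phenol (partly as phenoxide) directs to the para carbon, and the low temperature disfavours attack next to a benzyloxy group.

Step 5
Reactants: 9 4-bromo-2,6-bis(benzyloxy)phenol
Product: 10 5-bromo-1,3-bis(benzyloxy)-2-(methoxymethoxy)benzene
Conditions: NaH, MOMCl, THF/DMF, 0 °C to rt
Reagents that add atoms: chloromethyl methyl ether, COCCl
Why: O-alkylation of the sodium phenoxide; the acetal keeps the bromophenol from coupling with itself, survives the basic copper couplings and is later removed by acid without loss of benzyl ethers.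

Step 6
Reactants: 4 2,4,6-tris(benzyloxy)phenol; 10 5-bromo-1,3-bis(benzyloxy)-2-(methoxymethoxy)benzene
Product: 11 1,3-bis(benzyloxy)-2-(methoxymethoxy)-5-[2,4,6-tris(benzyloxy)phenoxy]benzene
Conditions: CuI (cat.), picolinic acid, K3PO4, DMSO, 90 °C, Ar
Reagents that add atoms: none
Why: Ullmann diaryl ether synthesis with a ligand system suited to 2,6-disubstituted phenols; the bromide of 10 has no ortho substituent, so the crowding lies on the nucleophile only.

Step 7
Reactants: 11 1,3-bis(benzyloxy)-2-(methoxymethoxy)-5-[2,4,6-tris(benzyloxy)phenoxy]benzene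
Product: 12 2,6-bis(benzyloxy)-4-[2,4,6-tris(benzyloxy)phenoxy]phenol
Conditions: conc. HCl (cat.), MeOH/THF, 50 °C
Reagents that add atoms: none
Why: Acid-catalysed acetal cleavage by transacetalisation; benzyl and diaryl ethers are inert, and the large excess of methanol intercepts the methoxymethyl cation before it can alkylate the electron-rich rings.

Step 8
Reactants: 13 2,3,4-trihydroxybenzaldehyde
Product: 14 2,3,4-tris(benzyloxy)benzaldehyde
Conditions: BnBr, K2CO3, DMF, 60 °C
Reagents that add atoms: benzyl bromide, BrCc1ccccc1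
Why: Williamson ether synthesis on all three phenoxides, a routine perbenzylation of this aldehyde.

Step 9
Reactants: 14 2,3,4-tris(benzyloxy)benzaldehyde
Product: 16 2,3,4-tris(benzyloxy)phenol, via 2,3,4-tris(benzyloxy)phenyl formate 15 (not isolated)
Conditions: mCPBA, CH2Cl2, 0 °C to rt; aq Na2SO3; then K2CO3, MeOH, rt
Reagents that add atoms: mCPBA, OOC(=O)c1cccc(Cl)c1
Why: Baeyer–Villiger oxidation with migration of the trialkoxyaryl group and methanolysis of the formate; it puts the new oxygen on the carbon that will carry the ring D ether.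

Step 10
Reactants: 16 2,3,4-tris(benzyloxy)phenol
Product: 17 2,3,4-tris(benzyloxy)-6-iodophenol
Conditions: I2, NaHCO3, THF/H2O, 0 °C to rt
Reagents that add atoms: iodine, II
Why: Electrophilic iodination through the phenoxide, which directs ortho and para; the para carbon carries a benzyloxy group and C5 is meta to the phenoxide oxygen, so iodine should enter at C6 only.

Step 11
Reactants: 17 2,3,4-tris(benzyloxy)-6-iodophenol
Product: 18 1,2,3-tris(benzyloxy)-5-iodo-4-(methoxymethoxy)benzene
Conditions: NaH, MOMCl, THF/DMF, 0 °C to rt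
Reagents that add atoms: chloromethyl methyl ether, COCCl
Why: O-alkylation of the phenoxide; masking the hydroxyl prevents self-coupling of the iodophenol in step 12.

Step 12
Reactants: 12 2,6-bis(benzyloxy)-4-[2,4,6-tris(benzyloxy)phenoxy]phenol; 18 1,2,3-tris(benzyloxy)-5-iodo-4-(methoxymethoxy)benzene
Product: 19 1,2,3-tris(benzyloxy)-4-(methoxymethoxy)-5-{2,6-bis(benzyloxy)-4-[2,4,6-tris(benzyloxy)phenoxy]phenoxy}benzene
Conditions: CuI, picolinic acid, K3PO4, DMSO, 100 °C, Ar
Reagents that add atoms: none
Why: Ullmann diaryl ether synthesis between a 2,6-disubstituted phenol and an ortho-substituted aryl halide; the iodide is used for its easier oxidative addition, and the ortho acetal oxygen can assist by chelating copper.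

Step 13
Reactants: 19 1,2,3-tris(benzyloxy)-4-(methoxymethoxy)-5-{2,6-bis(benzyloxy)-4-[2,4,6-tris(benzyloxy)phenoxy]phenoxy}benzene
Product: 20 2,3,4-tris(benzyloxy)-6-{2,6-bis(benzyloxy)-4-[2,4,6-tris(benzyloxy)phenoxy]phenoxy}phenol
Conditions: conc. HCl (cat.), MeOH/THF, 50 °C
Reagents that add atoms: none
Why: Acid-catalysed acetal cleavage as in step 7; the crowded acetal is cleaved readily and the benzyl ethers remain.

Step 14
Reactants: 20 2,3,4-tris(benzyloxy)-6-{2,6-bis(benzyloxy)-4-[2,4,6-tris(benzyloxy)phenoxy]phenoxy}phenol; 10 5-bromo-1,3-bis(benzyloxy)-2-(methoxymethoxy)benzene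
Product: 21 ABCD-aryl methoxymethyl ether
Conditions: CuI, picolinic acid, K3PO4, DMSO, 100 °C, Ar
Reagents that add atoms: none
Why: Ullmann diaryl ether synthesis with the same unhindered bromide as in step 6; the phenol is flanked by one benzyloxy and one aryloxy group, a degree of crowding the picolinate system accepts.

Step 15
Reactants: 21 ABCD-aryl methoxymethyl ether
Product: 22 ABCD-aryl alcohol (tetrameric phenol with the free hydroxyl on ring D)
Conditions: conc. HCl (cat.), MeOH/THF, 50 °C
Reagents that add atoms: none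
Why: Acid-catalysed acetal cleavage as in step 7, leaving the ten benzyl ethers and three diaryl ethers intact.

Step 16
Reactants: 22 ABCD-aryl alcohol; 23 trichloroethylene
Product: 25 (E)-1,2-dichlorovinyl ABCD-aryl ether, via dichloroacetylene 24 (not isolated)
Conditions: K2CO3, DMF, 70 °C
Reagents that add atoms: none
Why: Base-induced loss of HCl from trichloroethylene gives dichloroacetylene, to which the phenoxide adds with anti protonation to give the (E)-dichlorovinyl ether; this is the standard entry to aryl ynol ethers, and the linear electrophile is indifferent to the two ortho substituents.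

Step 17
Reactants: 26 squaric acid
Product: 27 3,4-bis(benzyloxy)cyclobut-3-ene-1,2-dione (dibenzyl squarate)
Conditions: BnOH, toluene, reflux, Dean–Stark
Reagents that add atoms: benzyl alcohol, OCc1ccccc1
Why: Self-catalysed esterification of the vinylogous carboxylic acid with azeotropic removal of water, the usual route from squaric acid and primary alcohols to dialkyl squarates.

Step 18
Reactants: 25 (E)-1,2-dichlorovinyl ABCD-aryl ether; 27 dibenzyl squarate
Product: 30 rac-2,3-bis(benzyloxy)-4-hydroxy-4-[(ABCD-aryloxy)ethynyl]cyclobut-2-en-1-one, via chloroethynyl ABCD-aryl ether 28 (not isolated), via lithium (ABCD-aryloxy)acetylide 29 (not isolated)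
Conditions: n-BuLi (2.2 equiv), THF, −78 to −40 °C; cannulated into 27 (excess), THF, −78 °C; pH 7 buffer; Et3N-treated silica
Reagents that add atoms: none
Why: The first equivalent of n-BuLi eliminates HCl to the chloroalkyne and the second effects Cl/Li exchange; the acetylide then adds 1,2 to one of the two equivalent carbonyl groups of the squarate, the established access to 4-alkynyl-4-hydroxycyclobutenones. The carbinol stereocentre forms as a racemate, which is of no consequence because it becomes trigonal in step 19; the neutral quench and basic silica keep the ynol ether from hydrating.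

Step 19
Reactants: 30 rac-2,3-bis(benzyloxy)-4-hydroxy-4-[(ABCD-aryloxy)ethynyl]cyclobut-2-en-1-one
Product: 33 2,3-bis(benzyloxy)-5-(ABCD-aryloxy)-1,4-benzoquinone, via enynyl ketene 31 (not isolated), via ring E diradical 32 (not isolated)
Conditions: degassed p-xylene (0.01 M), 138 °C, base-washed glassware
Reagents that add atoms: none
Why: Moore rearrangement of a 4-alkynyl-4-hydroxycyclobutenone, the closest known reaction type, here with an aryloxy group on the alkyne. Thermal conrotatory 4π opening of 30 breaks the bond between the carbonyl and carbinol carbons with the hydroxyl turning outward, as donor substituents at that carbon do, so the alkynyl group of ketene 31 lies cis to the ketene. The ketene carbon then bonds to the distal, oxygen-bearing alkyne carbon in a 6-endo-dig closure, which forms the C6–C1 bond of ring E and gives the aromatic diradical 32 (phenoxyl plus aryl sigma radical). Transfer of the hydroxyl hydrogen to the aryl radical centre delivers quinone 33, with its single ring hydrogen next to the aryloxy carbon. No stereocentre is created, and the racemic carbinol centre of 30 becomes a carbonyl carbon. The selectivity needed is six- over five-membered (5-exo-dig) closure: the six-ring path gains aromatic stabilisation, whereas the aryloxy group cannot stabilise the exocyclic vinyl radical of the five-ring path by conjugation as aryl, silyl or ester groups do. Regiochemistry within ring E is not in question because the carbonyl groups of squarate 27 are equivalent, so the squarate carbons become C3 to C6 and the ynol ether carbons C1 and C2. The aryl ynol ether has no hydrogen beta to oxygen on the aryl side, so the retro-ene loss that limits alkyl ynol ethers cannot occur; dilution and acid-free glassware guard against bimolecular ketene reactions and hydration.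

Step 20
Reactants: 33 2,3-bis(benzyloxy)-5-(ABCD-aryloxy)-1,4-benzoquinone
Product: 35 2,3,4-tris(benzyloxy)-6-(ABCD-aryloxy)phenol, via hydroquinone 34 (not isolated)
Conditions: Na2S2O4, THF/H2O, rt; organic phase dried under Ar; then BnBr (1.05 equiv), K2CO3, DMF, 0 °C to rt
Reagents that add atoms: benzyl bromide, BrCc1ccccc1
Why: Dithionite reduction of the quinone, then Williamson benzylation with one equivalent of benzyl bromide at the hydroxyl that has a C–H neighbour; the other hydroxyl lies between a benzyloxy group and the aryloxy group of the 2,6-disubstituted ring D. The hydroquinone is carried on under argon because it reoxidises readily.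

Step 21
Reactants: 36 5-bromo-1,2,3-trimethoxybenzene
Product: 37 5-bromobenzene-1,2,3-triol
Conditions: BBr3, CH2Cl2, −78 °C to rt; H2O
Reagents that add atoms: none
Why: Lewis-acid cleavage of aryl methyl ethers with BBr3; the aryl bromide is untouched.

Step 22
Reactants: 37 5-bromobenzene-1,2,3-triol
Product: 38 5-bromo-1,2,3-tris(benzyloxy)benzene
Conditions: BnBr, K2CO3, DMF, 60 °C, Ar
Reagents that add atoms: benzyl bromide, BrCc1ccccc1
Why: Williamson ether synthesis on the three phenoxides, run under argon because the bromopyrogallol is oxidation-prone in base.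

Step 23
Reactants: 35 2,3,4-tris(benzyloxy)-6-(ABCD-aryloxy)phenol; 38 5-bromo-1,2,3-tris(benzyloxy)benzene
Product: 39 hexadeca-O-benzyl ether of the target (1,2,3-tris(benzyloxy)-5-[2,3,4-tris(benzyloxy)-6-(ABCD-aryloxy)phenoxy]benzene)
Conditions: CuI, picolinic acid, K3PO4, DMSO, 100 °C, Ar
Reagents that add atoms: none
Why: Ullmann diaryl ether synthesis; the only free hydroxyl of 35 is the nucleophile and bromide 38 has no ortho substituent, the same polarity as in steps 6 and 14.

Step 24
Reactants: 39 hexadeca-O-benzyl ether of the target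
Product: 40 target hexamer CNP0114537.0
Conditions: H2 (1 atm), 10% Pd/C, THF/MeOH, rt
Reagents that add atoms: none
Why: Catalytic hydrogenolysis of all sixteen benzyl ethers under neutral conditions; diaryl ethers are not cleaved, and the oxidation-prone polyphenol is released without base or air.

## Compound list

1 | 2,4,6-trihydroxybenzaldehyde | O=Cc1c(O)cc(O)cc1O | starting material
2 | 2,4,6-tris(benzyloxy)benzaldehyde | O=Cc1c(OCc2ccccc2)cc(OCc2ccccc2)cc1OCc1ccccc1 | intermediate
3 | 2,4,6-tris(benzyloxy)phenyl formate | O=COc1c(OCc2ccccc2)cc(OCc2ccccc2)cc1OCc1ccccc1 | intermediate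
4 | 2,4,6-tris(benzyloxy)phenol | Oc1c(OCc2ccccc2)cc(OCc2ccccc2)cc1OCc1ccccc1 | intermediate
5 | 1,3-bis(benzyloxy)benzene | C(Oc1cccc(OCc2ccccc2)c1)c1ccccc1 | starting material
6 | 2,6-bis(benzyloxy)phenyllithium | [Li]c1c(OCc2ccccc2)cccc1OCc1ccccc1 | intermediate
7 | dimethyl 2,6-bis(benzyloxy)phenylboronate | COB(OC)c1c(OCc2ccccc2)cccc1OCc1ccccc1 | intermediate
8 | 2,6-bis(benzyloxy)phenol | Oc1c(OCc2ccccc2)cccc1OCc1ccccc1 | intermediate
9 | 4-bromo-2,6-bis(benzyloxy)phenol | Oc1c(OCc2ccccc2)cc(Br)cc1OCc1ccccc1 | intermediate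
10 | 5-bromo-1,3-bis(benzyloxy)-2-(methoxymethoxy)benzene | COCOc1c(OCc2ccccc2)cc(Br)cc1OCc1ccccc1 | intermediate
11 | 1,3-bis(benzyloxy)-2-(methoxymethoxy)-5-[2,4,6-tris(benzyloxy)phenoxy]benzene | COCOc1c(OCc2ccccc2)cc(Oc2c(OCc3ccccc3)cc(OCc3ccccc3)cc2OCc2ccccc2)cc1OCc1ccccc1 | intermediate
12 | 2,6-bis(benzyloxy)-4-[2,4,6-tris(benzyloxy)phenoxy]phenol | Oc1c(OCc2ccccc2)cc(Oc2c(OCc3ccccc3)cc(OCc3ccccc3)cc2OCc2ccccc2)cc1OCc1ccccc1 | intermediate
13 | 2,3,4-trihydroxybenzaldehyde | O=Cc1ccc(O)c(O)c1O | starting material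
14 | 2,3,4-tris(benzyloxy)benzaldehyde | O=Cc1ccc(OCc2ccccc2)c(OCc2ccccc2)c1OCc1ccccc1 | intermediate
15 | 2,3,4-tris(benzyloxy)phenyl formate | O=COc1ccc(OCc2ccccc2)c(OCc2ccccc2)c1OCc1ccccc1 | intermediate
16 | 2,3,4-tris(benzyloxy)phenol | Oc1ccc(OCc2ccccc2)c(OCc2ccccc2)c1OCc1ccccc1 | intermediate
17 | 2,3,4-tris(benzyloxy)-6-iodophenol | Oc1c(I)cc(OCc2ccccc2)c(OCc2ccccc2)c1OCc1ccccc1 | intermediate
18 | 1,2,3-tris(benzyloxy)-5-iodo-4-(methoxymethoxy)benzene | COCOc1c(I)cc(OCc2ccccc2)c(OCc2ccccc2)c1OCc1ccccc1 | intermediate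
19 | 1,2,3-tris(benzyloxy)-4-(methoxymethoxy)-5-{2,6-bis(benzyloxy)-4-[2,4,6-tris(benzyloxy)phenoxy]phenoxy}benzene | COCOc1c(Oc2c(OCc3ccccc3)cc(Oc3c(OCc4ccccc4)cc(OCc4ccccc4)cc3OCc3ccccc3)cc2OCc2ccccc2)cc(OCc2ccccc2)c(OCc2ccccc2)c1OCc1ccccc1 | intermediate
20 | 2,3,4-tris(benzyloxy)-6-{2,6-bis(benzyloxy)-4-[2,4,6-tris(benzyloxy)phenoxy]phenoxy}phenol | Oc1c(Oc2c(OCc3ccccc3)cc(Oc3c(OCc4ccccc4)cc(OCc4ccccc4)cc3OCc3ccccc3)cc2OCc2ccccc2)cc(OCc2ccccc2)c(OCc2ccccc2)c1OCc1ccccc1 | intermediate
21 | ABCD-aryl methoxymethyl ether | COCOc1c(OCc2ccccc2)cc(Oc2c(OCc3ccccc3)c(OCc3ccccc3)c(OCc3ccccc3)cc2Oc2c(OCc3ccccc3)cc(Oc3c(OCc4ccccc4)cc(OCc4ccccc4)cc3OCc3ccccc3)cc2OCc2ccccc2)cc1OCc1ccccc1 | intermediate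
22 | ABCD-aryl alcohol (tetrameric phenol, free hydroxyl on ring D) | Oc1c(OCc2ccccc2)cc(Oc2c(OCc3ccccc3)c(OCc3ccccc3)c(OCc3ccccc3)cc2Oc2c(OCc3ccccc3)cc(Oc3c(OCc4ccccc4)cc(OCc4ccccc4)cc3OCc3ccccc3)cc2OCc2ccccc2)cc1OCc1ccccc1 | intermediate
23 | trichloroethylene | ClC=C(Cl)Cl | starting material
24 | dichloroacetylene | ClC#CCl | intermediate
25 | (E)-1,2-dichlorovinyl ABCD-aryl ether | Cl/C=C(/Cl)Oc1c(OCc2ccccc2)cc(Oc2c(OCc3ccccc3)c(OCc3ccccc3)c(OCc3ccccc3)cc2Oc2c(OCc3ccccc3)cc(Oc3c(OCc4ccccc4)cc(OCc4ccccc4)cc3OCc3ccccc3)cc2OCc2ccccc2)cc1OCc1ccccc1 | intermediate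
26 | squaric acid | OC1=C(O)C(=O)C1=O | starting material
27 | 3,4-bis(benzyloxy)cyclobut-3-ene-1,2-dione (dibenzyl squarate) | O=C1C(=O)C(OCc2ccccc2)=C1OCc1ccccc1 | intermediate
28 | chloroethynyl ABCD-aryl ether | ClC#COc1c(OCc2ccccc2)cc(Oc2c(OCc3ccccc3)c(OCc3ccccc3)c(OCc3ccccc3)cc2Oc2c(OCc3ccccc3)cc(Oc3c(OCc4ccccc4)cc(OCc4ccccc4)cc3OCc3ccccc3)cc2OCc2ccccc2)cc1OCc1ccccc1 | intermediate
29 | lithium (ABCD-aryloxy)acetylide | [Li]C#COc1c(OCc2ccccc2)cc(Oc2c(OCc3ccccc3)c(OCc3ccccc3)c(OCc3ccccc3)cc2Oc2c(OCc3ccccc3)cc(Oc3c(OCc4ccccc4)cc(OCc4ccccc4)cc3OCc3ccccc3)cc2OCc2ccccc2)cc1OCc1ccccc1 | intermediate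
30 | rac-2,3-bis(benzyloxy)-4-hydroxy-4-[(ABCD-aryloxy)ethynyl]cyclobut-2-en-1-one | O=C1C(OCc2ccccc2)=C(OCc2ccccc2)C1(O)C#COc1c(OCc2ccccc2)cc(Oc2c(OCc3ccccc3)c(OCc3ccccc3)c(OCc3ccccc3)cc2Oc2c(OCc3ccccc3)cc(Oc3c(OCc4ccccc4)cc(OCc4ccccc4)cc3OCc3ccccc3)cc2OCc2ccccc2)cc1OCc1ccccc1 | intermediate
31 | (Z)-2,3-bis(benzyloxy)-4-hydroxy-6-(ABCD-aryloxy)hexa-1,3-dien-5-yn-1-one (enynyl ketene) | O=C=C(OCc1ccccc1)/C(OCc1ccccc1)=C(/O)C#COc1c(OCc2ccccc2)cc(Oc2c(OCc3ccccc3)c(OCc3ccccc3)c(OCc3ccccc3)cc2Oc2c(OCc3ccccc3)cc(Oc3c(OCc4ccccc4)cc(OCc4ccccc4)cc3OCc3ccccc3)cc2OCc2ccccc2)cc1OCc1ccccc1 | intermediate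
32 | ring E diradical (2,3-bis(benzyloxy)-4-hydroxy-6-(ABCD-aryloxy)phenoxyl with a sigma radical at C5) | [O]c1c(OCc2ccccc2)c(OCc2ccccc2)c(O)[c]c1Oc1c(OCc2ccccc2)cc(Oc2c(OCc3ccccc3)c(OCc3ccccc3)c(OCc3ccccc3)cc2Oc2c(OCc3ccccc3)cc(Oc3c(OCc4ccccc4)cc(OCc4ccccc4)cc3OCc3ccccc3)cc2OCc2ccccc2)cc1OCc1ccccc1 | intermediate
33 | 2,3-bis(benzyloxy)-5-(ABCD-aryloxy)-1,4-benzoquinone | O=C1C(OCc2ccccc2)=C(OCc2ccccc2)C(=O)C=C1Oc1c(OCc2ccccc2)cc(Oc2c(OCc3ccccc3)c(OCc3ccccc3)c(OCc3ccccc3)cc2Oc2c(OCc3ccccc3)cc(Oc3c(OCc4ccccc4)cc(OCc4ccccc4)cc3OCc3ccccc3)cc2OCc2ccccc2)cc1OCc1ccccc1 | intermediate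
34 | 2,3-bis(benzyloxy)-5-(ABCD-aryloxy)benzene-1,4-diol (hydroquinone) | Oc1c(OCc2ccccc2)c(OCc2ccccc2)c(O)cc1Oc1c(OCc2ccccc2)cc(Oc2c(OCc3ccccc3)c(OCc3ccccc3)c(OCc3ccccc3)cc2Oc2c(OCc3ccccc3)cc(Oc3c(OCc4ccccc4)cc(OCc4ccccc4)cc3OCc3ccccc3)cc2OCc2ccccc2)cc1OCc1ccccc1 | intermediate
35 | 2,3,4-tris(benzyloxy)-6-(ABCD-aryloxy)phenol | Oc1c(OCc2ccccc2)c(OCc2ccccc2)c(OCc2ccccc2)cc1Oc1c(OCc2ccccc2)cc(Oc2c(OCc3ccccc3)c(OCc3ccccc3)c(OCc3ccccc3)cc2Oc2c(OCc3ccccc3)cc(Oc3c(OCc4ccccc4)cc(OCc4ccccc4)cc3OCc3ccccc3)cc2OCc2ccccc2)cc1OCc1ccccc1 | intermediate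
36 | 5-bromo-1,2,3-trimethoxybenzene | COc1cc(Br)cc(OC)c1OC | starting material
37 | 5-bromobenzene-1,2,3-triol | Oc1cc(Br)cc(O)c1O | intermediate
38 | 5-bromo-1,2,3-tris(benzyloxy)benzene | Brc1cc(OCc2ccccc2)c(OCc2ccccc2)c(OCc2ccccc2)c1 | intermediate
39 | hexadeca-O-benzyl ether of the target | c1c(OCc2ccccc2)c(OCc2ccccc2)c(OCc2ccccc2)cc1Oc1c(OCc2ccccc2)c(OCc2ccccc2)c(OCc2ccccc2)cc1Oc1c(OCc2ccccc2)cc(Oc2c(OCc3ccccc3)c(OCc3ccccc3)c(OCc3ccccc3)cc2Oc2c(OCc3ccccc3)cc(Oc3c(OCc4ccccc4)cc(OCc4ccccc4)cc3OCc3ccccc3)cc2OCc2ccccc2)cc1OCc1ccccc1 | intermediate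
40 | CNP0114537.0 (hexameric phenyl ether with sixteen free hydroxyls) | Oc1cc(O)c(Oc2cc(O)c(Oc3cc(O)c(O)c(O)c3Oc3cc(O)c(Oc4cc(O)c(O)c(O)c4Oc4cc(O)c(O)c(O)c4)c(O)c3)c(O)c2)c(O)c1 | target

## Step count and risks

Total: 24 steps. Longest linear sequence: 15 steps from 5 (steps 3, 4, 5, 6, 7, 12, 13, 14, 15, 16, 18, 19, 20, 23, 24).

**Step 19 (key step).** The most likely failure is closure of the enynyl ketene at the proximal alkyne carbon, which would give an alkylidene cyclopentenedione instead of the quinone; the partition between the two diradical paths has not been established for an aryloxy-substituted alkyne. A second possibility is acid-triggered rearrangement of the ynol ether carbinol before ring opening.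
Fallback: set out from 30 and semihydrogenate the alkyne (H2, Pd/CaCO3 poisoned with Pb(OAc)2, quinoline, EtOAc) to rac-2,3-bis(benzyloxy)-4-hydroxy-4-[(Z)-2-(ABCD-aryloxy)vinyl]cyclobut-2-en-1-one F1. Heating F1 in toluene should open the ring and close ring E by 6π electrocyclisation, a pericyclic path with no diradical and no five-ring option, forming the same C6–C1 bond. Tautomerisation would give hydroquinone 34, where the route is rejoined at the benzylation stage of step 20.

**Step 12.** The coupling may stall because both partners carry ortho substituents, with protodeiodination of 18 and slow oxidation of the phenoxide taking over.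
Fallback: set out from 12 and use a ring C partner whose leaving group is activated by an ortho formyl group that also serves as the masked phenol. Formylation of 38 (Cl2CHOMe, SnCl4, CH2Cl2, −20 °C) at the position ortho to bromine would give 6-bromo-2,3,4-tris(benzyloxy)benzaldehyde F2. Copper-mediated coupling of F2 with 12 (CuI, picolinic acid, K3PO4, DMSO, 90 °C) would give 2,3,4-tris(benzyloxy)-6-{2,6-bis(benzyloxy)-4-[2,4,6-tris(benzyloxy)phenoxy]phenoxy}benzaldehyde F3. Baeyer–Villiger oxidation (mCPBA) to the corresponding aryl formate F4, not isolated, and methanolysis (K2CO3, MeOH) would give 20, where the route is rejoined without steps 8 to 13.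

**Step 18.** Butyllithium or a second acetylide may attack the squarate, the lithium alkoxide of the adduct may open on warming, and the ynol ether may hydrate during work-up.
Fallback: set out from 25 and quench acetylide 29 with Me3SiCl to isolate trimethylsilylethynyl ABCD-aryl ether F5. Fluoride-catalysed addition of F5 to 27 (Bu4NF cat., THF, −20 °C) should give rac-2,3-bis(benzyloxy)-4-(trimethylsilyloxy)-4-[(ABCD-aryloxy)ethynyl]cyclobut-2-en-1-one F6 without a free alkoxide or organolithium in the presence of the squarate. Mild methanolysis (K2CO3, MeOH, 0 °C) would return 30.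

**Step 20.** Alkylation may not discriminate well enough between the two hydroxyls, giving ether formation at the crowded hydroxyl or at both.
Fallback: set out from 30 and fix the regiochemistry by the origin of the oxygens. Semihydrogenation as above gives F1. Benzylation of its tertiary hydroxyl (BnBr, Ag2O, MeCN) would give rac-2,3,4-tris(benzyloxy)-4-[(Z)-2-(ABCD-aryloxy)vinyl]cyclobut-2-en-1-one F7. Thermolysis in toluene should then give 35 directly, since the carbinol oxygen becomes the benzyl ether next to the ring C–H and the ketene oxygen becomes the free hydroxyl. The route is rejoined at 35.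

**Step 23.** Ether formation at the hydroxyl of 35, flanked by a benzyloxy and a bulky aryloxy group, may be too slow at 100 °C, leaving time for oxidation of the electron-rich phenoxide and reduction of the bromide.
Fallback: set out from 35 and reverse the polarity of the ring F partner. Bromide 38 would be converted (n-BuLi, THF, −78 °C; B(Oi-Pr)3; aq HCl) into 3,4,5-tris(benzyloxy)phenylboronic acid F8. Chan–Lam coupling of F8 with 35 (Cu(OAc)2, pyridine, 4 Å molecular sieves, CH2Cl2, rt, air), an oxidative coupling through trivalent copper at room temperature, would give 39, where the route is rejoined.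

## Further compounds

F1 | step 19 | rac-2,3-bis(benzyloxy)-4-hydroxy-4-[(Z)-2-(ABCD-aryloxy)vinyl]cyclobut-2-en-1-one | O=C1C(OCc2ccccc2)=C(OCc2ccccc2)C1(O)/C=C\Oc1c(OCc2ccccc2)cc(Oc2c(OCc3ccccc3)c(OCc3ccccc3)c(OCc3ccccc3)cc2Oc2c(OCc3ccccc3)cc(Oc3c(OCc4ccccc4)cc(OCc4ccccc4)cc3OCc3ccccc3)cc2OCc2ccccc2)cc1OCc1ccccc1
F2 | step 12 | 6-bromo-2,3,4-tris(benzyloxy)benzaldehyde | O=Cc1c(Br)cc(OCc2ccccc2)c(OCc2ccccc2)c1OCc1ccccc1
F3 | step 12 | 2,3,4-tris(benzyloxy)-6-{2,6-bis(benzyloxy)-4-[2,4,6-tris(benzyloxy)phenoxy]phenoxy}benzaldehyde | O=Cc1c(Oc2c(OCc3ccccc3)cc(Oc3c(OCc4ccccc4)cc(OCc4ccccc4)cc3OCc3ccccc3)cc2OCc2ccccc2)cc(OCc2ccccc2)c(OCc2ccccc2)c1OCc1ccccc1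
F4 | step 12 | 2,3,4-tris(benzyloxy)-6-{2,6-bis(benzyloxy)-4-[2,4,6-tris(benzyloxy)phenoxy]phenoxy}phenyl formate | O=COc1c(Oc2c(OCc3ccccc3)cc(Oc3c(OCc4ccccc4)cc(OCc4ccccc4)cc3OCc3ccccc3)cc2OCc2ccccc2)cc(OCc2ccccc2)c(OCc2ccccc2)c1OCc1ccccc1
F5 | step 18 | trimethylsilylethynyl ABCD-aryl ether | C[Si](C)(C)C#COc1c(OCc2ccccc2)cc(Oc2c(OCc3ccccc3)c(OCc3ccccc3)c(OCc3ccccc3)cc2Oc2c(OCc3ccccc3)cc(Oc3c(OCc4ccccc4)cc(OCc4ccccc4)cc3OCc3ccccc3)cc2OCc2ccccc2)cc1OCc1ccccc1
F6 | step 18 | rac-2,3-bis(benzyloxy)-4-(trimethylsilyloxy)-4-[(ABCD-aryloxy)ethynyl]cyclobut-2-en-1-one | O=C1C(OCc2ccccc2)=C(OCc2ccccc2)C1(O[Si](C)(C)C)C#COc1c(OCc2ccccc2)cc(Oc2c(OCc3ccccc3)c(OCc3ccccc3)c(OCc3ccccc3)cc2Oc2c(OCc3ccccc3)cc(Oc3c(OCc4ccccc4)cc(OCc4ccccc4)cc3OCc3ccccc3)cc2OCc2ccccc2)cc1OCc1ccccc1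
F7 | step 20 | rac-2,3,4-tris(benzyloxy)-4-[(Z)-2-(ABCD-aryloxy)vinyl]cyclobut-2-en-1-one | O=C1C(OCc2ccccc2)=C(OCc2ccccc2)C1(OCc1ccccc1)/C=C\Oc1c(OCc2ccccc2)cc(Oc2c(OCc3ccccc3)c(OCc3ccccc3)c(OCc3ccccc3)cc2Oc2c(OCc3ccccc3)cc(Oc3c(OCc4ccccc4)cc(OCc4ccccc4)cc3OCc3ccccc3)cc2OCc2ccccc2)cc1OCc1ccccc1
F8 | step 23 | 3,4,5-tris(benzyloxy)phenylboronic acid | OB(O)c1cc(OCc2ccccc2)c(OCc2ccccc2)c(OCc2ccccc2)c1
A1 | alternative 1 | cyclopentadienyl[η6-2,5-dichloro-1,3-bis(methoxymethoxy)benzene]ruthenium hexafluorophosphate | COCOc1cc(Cl)cc(OCOC)c1Cl.[Ru+2].c1cc[cH-]c1.F[P-](F)(F)(F)(F)F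
A2 | alternative 1 | CDEF phenol with eleven benzyl ethers (free hydroxyl on ring C) | Oc1cc(OCc2ccccc2)c(OCc2ccccc2)c(OCc2ccccc2)c1Oc1cc(OCc2ccccc2)c(Oc2cc(OCc3ccccc3)c(OCc3ccccc3)c(OCc3ccccc3)c2Oc2cc(OCc3ccccc3)c(OCc3ccccc3)c(OCc3ccccc3)c2)c(OCc2ccccc2)c1
A3 | alternative 1 | hexamer with ring B as bis(methoxymethyl) ether and fourteen benzyl ethers | COCOc1cc(Oc2c(OCc3ccccc3)cc(OCc3ccccc3)cc2OCc2ccccc2)cc(OCOC)c1Oc1cc(OCc2ccccc2)c(OCc2ccccc2)c(OCc2ccccc2)c1Oc1cc(OCc2ccccc2)c(Oc2cc(OCc3ccccc3)c(OCc3ccccc3)c(OCc3ccccc3)c2Oc2cc(OCc3ccccc3)c(OCc3ccccc3)c(OCc3ccccc3)c2)c(OCc2ccccc2)c1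
A4 | alternative 2 | (Z)-3-(dimethylamino)-2-[2,4,6-tris(benzyloxy)phenoxy]acrolein | CN(C)/C=C(\Oc1c(OCc2ccccc2)cc(OCc2ccccc2)cc1OCc1ccccc1)C=O
A5 | alternative 2 | 1,3-bis(benzyloxy)acetone | O=C(COCc1ccccc1)COCc1ccccc1
A6 | alternative 2 | 2,6-bis(benzyloxy)-4-[2,4,6-tris(benzyloxy)phenoxy]phenol (identical with compound 12) | Oc1c(OCc2ccccc2)cc(Oc2c(OCc3ccccc3)cc(OCc3ccccc3)cc2OCc2ccccc2)cc1OCc1ccccc1
A7 | alternative 3 | dimethyl 1,3-acetonedicarboxylate | COC(=O)CC(=O)CC(=O)OC
A8 | alternative 3 | dimethyl 2-(BCDEF-aryloxy)malonate with thirteen benzyl ethers | COC(=O)C(Oc1cc(OCc2ccccc2)c(Oc2cc(OCc3ccccc3)c(OCc3ccccc3)c(OCc3ccccc3)c2Oc2cc(OCc3ccccc3)c(Oc3cc(OCc4ccccc4)c(OCc4ccccc4)c(OCc4ccccc4)c3Oc3cc(OCc4ccccc4)c(OCc4ccccc4)c(OCc4ccccc4)c3)c(OCc3ccccc3)c2)c(OCc2ccccc2)c1)C(=O)OC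
A9 | alternative 3 | hexamer with ring A as dimethyl 2,4,6-trihydroxy-5-aryloxyisophthalate | COC(=O)c1c(O)c(C(=O)OC)c(O)c(c1O)Oc1cc(OCc2ccccc2)c(Oc2cc(OCc3ccccc3)c(OCc3ccccc3)c(OCc3ccccc3)c2Oc2cc(OCc3ccccc3)c(Oc3cc(OCc4ccccc4)c(OCc4ccccc4)c(OCc4ccccc4)c3Oc3cc(OCc4ccccc4)c(OCc4ccccc4)c(OCc4ccccc4)c3)c(OCc3ccccc3)c2)c(OCc2ccccc2)c1
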